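The runs come from a simulation on assumed constants, and the scatter is random.

By the steps thought possible, the free coupling partner, plus one for each mono adduct, plus two for each double product or isomer of the product, stays equal to the coupling partner charged.

| flask | solid substrate | coupling partner | remark | time |
|---|---|---|---|---|
| beta | 0.50 M | 0.525 M | the very flask that is asked about, followed so far |  |
| gamma | 0.50 M | 0.79 M | run made earlier |  |
| flask | 0.50 M | 0.525 M |  | 1.0 h |

| run | time / min | double product / % | starting material / % | solid substrate / % |
|---|---|---|---|---|
| beta | 2.50 | 0 | 6 | 94 |
| beta | 5.00 | 1 | 6 | 92 |
| beta | 8.00 | 0 | 10 | 90 |
| beta | 10.0 | 0 | 14 | 82 |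
| beta | 12.0 | 3 | 10 | 86 |
| gamma | 4.00 | 4 | 6 | 94 |
| gamma | 10.0 | 3 | 8 | 88 |
| gamma | 20.0 | 5 | 15 | 74 |
| gamma | 30.0 | 14 | 17 | 60 |
| gamma | 40.0 | 22 | 19 | 49 |

(standard deviation of a reading: 2 percentage points)

- solid, in amounts per volume of the solution: solid substrate
- steps thought possible: starting material + coupling partner -> mono adduct; coupling partner + mono adduct -> double product; solid substrate <-> starting material; double product <-> isomer of the product
- at the start none of the solid substrate is in solution
- starting material means what is dissolved; the solid is not counted in it

- south-east: doubling the solubility of the solid substrate, all else as stated
- north: doubling the dissolution coefficient of the solid substrate, all else as stated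
- south: doubling the amount of coupling partner, all else as stated

- how much double product there is at 1.0 h, in percent of the solid substrate charged
- concentration of starting material in solution at 15 min, in percent of saturation
- the change that raises the amount of double product at 1.0 h, in percent of the solid substrate charged most ("none" if none brings more than 2 percentage points) (south-east / north / south / none)
- amount of double product at 1.0 h, in percent of the solid substrate charged, after north

For flask beta I reckon half the coupling partner charged, over the solid substrate charged: 52.5%, the ceiling on double product. Coupling partner is the limiting reagent for double product in beta, since half its charge is less than the solid substrate.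

Now I read gamma's columns against its own ceiling of 79.0%. Its double product starts late, 5% at 20.0 min, and reaches 22% at 40.0 min. In that last row 10.0% stands in no column, so by the steps listed it is mono adduct or isomer of the product. Beta, with less coupling partner, reads 3% at 12.0 min.

So I expect beta to lie well under its ceiling at 1.0 h. South lifts that ceiling to 100% of the solid substrate charged, since half its doubled coupling partner then exceeds the solid substrate, which becomes the limit; north and south-east leave the ceiling where it stands.

The forecast gives 24%, 16% of saturation, 32% after north, and south as the best change, “with coupling partner running low and starting material piling up”. Its figure after north stays below the ceiling.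

The simulation gives 22.3%, 20.6%, 27.3% and south, with south adding 16 percentage points, south-east 6.1 points and north 5 points. The forecast's numbers fall within their margins, and its choice is right.

    starting material + coupling partner → mono adduct (k = 0.0940 M⁻¹ min⁻¹)
    coupling partner + mono adduct → double product (k = 0.320 M⁻¹ min⁻¹)
    solid substrate ⇌ starting material, rate k3*(cs3 - [starting material]) while solid is left; crystals form when [starting material] > cs3 (solubility = 0.350 M, k = 0.0220 min⁻¹)
    double product ⇌ isomer of the product (K = 0.540, k = 0.0190 min⁻¹)

Flask beta is not at rest at 1.0 h: 37% of its coupling partner and 33.1% of solid substrate are still there. At 10.0 h beta shows 0% of its coupling partner, 0% solid substrate, 30.5% double product, 16.4% isomer of the product and 11.2% mono adduct. Double product, isomer and half the mono adduct then sum to 52.5%, which is the ceiling of 52.5%.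

With 2.1 M of coupling partner, half that charge exceeds the solid substrate, so solid substrate becomes the limiting charge in that flask, and the same reckoning, taken on the smaller of the two, gives a ceiling of 100%. It gives 53.3% double product at 1.00 h, with 66% of its coupling partner still there.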